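The route rests on cutting the C6–C7 bond of the benzo ring (naphthoquinone numbering: C1/C4 carbonyls, C2 acetoxy, C3 isopropyl, C7 methyl, C8 side chain). A hexasubstituted trimethoxybenzene carrying an allyl group on C4a and a tertiary isopropenyl carbinol (future C8) on C8a (compound 21) is closed by ring-closing metathesis to the 5,8-dihydronaphthalen-8-ol 22. In one operation this forms the six-membered ring and fixes methyl at C7 and the 4-methylpent-4-enyl chain at C8. The C8 hydroxyl and the C5 methylene then sit 1,4 to each other, so loss of water aromatizes the ring. Oxidation, methoxy hydrolysis and acetylation finish the quinone.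

Key step: step 12

Remark: 21 and 22 are racemic at the carbinol carbon, which becomes an aromatic carbon in step 13; their SMILES carry no stereodescriptor, and the target has no stereocentre.

Remark: in-flask species are numbered when they react with a further reagent or are cleaved at a non-hydrogen bond on work-up (aryllithiums, the α-chloro ether, the acyl imidazole, the amide adduct); metal alkoxides and carboxylates that are only protonated on work-up count as the salt form of the product.

Step 1
Reactants: 1 1,2,4-trimethoxybenzene; 2 acetone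
Product: 4 2-(2,3,6-trimethoxyphenyl)propan-2-ol, via aryllithium 3 (not isolated)
Conditions: n-BuLi, THF, 0 °C to rt; then acetone, −78 °C to rt; H2O
Reagents that add atoms: none
Why: Directed ortho-lithiation removes the C3 proton of 1, the one flanked by two methoxy groups, and the aryllithium adds 1,2 to acetone.

Step 2
Reactants: 4 2-(2,3,6-trimethoxyphenyl)propan-2-ol
Product: 5 2-isopropyl-1,3,4-trimethoxybenzene
Conditions: Et3SiH, CF3CO2H, CH2Cl2, 0 °C to rt
Reagents that add atoms: none
Why: Ionic hydrogenation: acid ionizes the tertiary benzylic alcohol and the silane delivers hydride to the cation, leaving the aryl methyl ethers untouched.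

Step 3
Reactants: 5 2-isopropyl-1,3,4-trimethoxybenzene
Product: 7 3-isopropyl-2,4,5-trimethoxybenzaldehyde, via α-chloro ether 6 (not isolated)
Conditions: Cl2CHOMe, TiCl4, CH2Cl2, −10 to 0 °C; then H2O
Reagents that add atoms: dichloromethyl methyl ether, COC(Cl)Cl; water, O
Why: Rieche formylation should attack C6 of 5 (ortho to the 1-methoxy and para to the 3-methoxy group) in preference to C5 (one ortho-methoxy donor, para to isopropyl), and water hydrolyses the α-chloro ether to the aldehyde.

Step 4
Reactants: 7 3-isopropyl-2,4,5-trimethoxybenzaldehyde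
Product: 8 2-bromo-5-isopropyl-3,4,6-trimethoxybenzaldehyde
Conditions: Br2, NaOAc, AcOH, rt
Reagents that add atoms: bromine, BrBr
Why: Electrophilic aromatic bromination at the only remaining ring hydrogen, which is ortho to a methoxy group; acetate buffers the HBr so that ethers and aldehyde survive.

Step 5
Reactants: 8 2-bromo-5-isopropyl-3,4,6-trimethoxybenzaldehyde
Product: 9 (2-bromo-5-isopropyl-3,4,6-trimethoxyphenyl)methanol
Conditions: NaBH4, MeOH, 0 °C
Reagents that add atoms: none
Why: Borohydride reduction of the aldehyde; the aryl bromide and the ethers are inert.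

Step 6
Reactants: 9 (2-bromo-5-isopropyl-3,4,6-trimethoxyphenyl)methanol
Product: 10 1-bromo-2-(bromomethyl)-4-isopropyl-3,5,6-trimethoxybenzene
Conditions: PBr3, CH2Cl2, 0 °C
Reagents that add atoms: phosphorus tribromide, BrP(Br)Br
Why: Conversion of a primary benzylic alcohol into the bromide by SN2 displacement of its phosphite ester; the ring bromide is not touched.

Step 7
Reactants: 10 1-bromo-2-(bromomethyl)-4-isopropyl-3,5,6-trimethoxybenzene; 11 vinylmagnesium bromide
Product: 12 1-allyl-2-bromo-5-isopropyl-3,4,6-trimethoxybenzene
Conditions: CuI (10 mol%), THF, −30 to 0 °C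
Reagents that add atoms: none
Why: Copper-catalysed coupling of a benzylic bromide with a vinyl Grignard reagent (through a vinylcuprate) builds the allyl group, and the aryl bromide does not react at this temperature.

Step 8
Reactants: 13 5-oxohexanoic acid
Product: 14 5-methylhex-5-enoic acid
Conditions: Ph3PCH3Br, KOtBu, THF, 0 °C to rt; then 1 M HCl
Reagents that add atoms: methyltriphenylphosphonium bromide, C[P+](c1ccccc1)(c1ccccc1)c1ccccc1.[Br-]
Why: Wittig methylenation of the methyl ketone; the carboxylate formed by the first equivalent of base is inert to the ylide.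

Step 9
Reactants: 14 5-methylhex-5-enoic acid
Product: 16 N-methoxy-N,5-dimethylhex-5-enamide, via acyl imidazole 15 (not isolated)
Conditions: CDI, CH2Cl2, rt; then MeNHOMe·HCl, rt
Reagents that add atoms: N,O-dimethylhydroxylamine hydrochloride, CNOC.Cl
Why: Weinreb amide formation: carbonyldiimidazole activates the acid as the acyl imidazole, which the hydroxylamine aminolyses; the alkene is a spectator.

Step 10
Reactants: 12 1-allyl-2-bromo-5-isopropyl-3,4,6-trimethoxybenzene; 16 N-methoxy-N,5-dimethylhex-5-enamide
Product: 19 1-(2-allyl-4-isopropyl-3,5,6-trimethoxyphenyl)-5-methylhex-5-en-1-one, via aryllithium 17 (not isolated), via tetrahedral adduct 18 (not isolated)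
Conditions: n-BuLi, THF, −78 °C; then 16, −78 to 0 °C; H2O
Reagents that add atoms: none
Why: Bromine–lithium exchange at −78 °C outruns deprotonation of the allyl methylene, and the aryllithium acylates once on the Weinreb amide because the chelated adduct survives until hydrolysis.

Step 11
Reactants: 19 1-(2-allyl-4-isopropyl-3,5,6-trimethoxyphenyl)-5-methylhex-5-en-1-one; 20 isopropenylmagnesium bromide
Product: 21 3-(2-allyl-4-isopropyl-3,5,6-trimethoxyphenyl)-2,7-dimethylocta-1,7-dien-3-ol (racemic)
Conditions: LaCl3·2LiCl, THF, 0 °C to rt; then H2O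
Reagents that add atoms: none
Why: Grignard 1,2-addition to the ketone, with LaCl3·2LiCl activating the hindered carbonyl and suppressing enolization; the new carbinol centre forms as a racemate, which is immaterial because it becomes sp2 in step 13.

Step 12
Reactants: 21 3-(2-allyl-4-isopropyl-3,5,6-trimethoxyphenyl)-2,7-dimethylocta-1,7-dien-3-ol (racemic)
Product: 22 6-isopropyl-5,7,8-trimethoxy-2-methyl-1-(4-methylpent-4-en-1-yl)-1,4-dihydronaphthalen-1-ol (racemic)
Conditions: second-generation Grubbs catalyst (H2IMes)(PCy3)Cl2Ru=CHPh (5 mol%), 1,4-benzoquinone (10 mol%), CH2Cl2 (0.01 M), 40 °C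
Reagents that add atoms: none
Why: The ruthenium benzylidene exchanges onto the monosubstituted allyl alkene, the new alkylidene undergoes intramolecular [2+2] cycloaddition with the isopropenyl group on the neighbouring carbinol carbon, and cycloreversion of the ruthenacyclobutane releases the C6=C7 alkene, ethylene being lost in turnover. The closest known reaction type is ring-closing metathesis of octa-1,7-dienes that carry a gem-disubstituted alkene beside a tertiary allylic alcohol, as used in metathesis–dehydration routes to arenes. The ring closes as a six-membered carbocycle (C4a, C5, C6, C7, C8, C8a) with the new double bond endocyclic, the aromatic C4a–C8a bond holding the two arms ortho to each other. No stereocentre is created, and the racemic carbinol centre at C8 is erased on aromatization. The step needs site selectivity among three alkenes: the catalyst loads on the only monosubstituted alkene, six-membered closure onto the adjacent isopropenyl group outruns nine-membered closure onto the remote 1,1-disubstituted alkene, high dilution disfavours intermolecular metathesis, and 1,4-benzoquinone suppresses ruthenium hydride migration of the allyl double bond. Partial loss of water from 22 in the flask would be harmless, since step 13 completes it.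

Step 13
Reactants: 22 6-isopropyl-5,7,8-trimethoxy-2-methyl-1-(4-methylpent-4-en-1-yl)-1,4-dihydronaphthalen-1-ol (racemic)
Product: 23 3-isopropyl-1,2,4-trimethoxy-7-methyl-8-(4-methylpent-4-en-1-yl)naphthalene
Conditions: PPTS (10 mol%), CH2Cl2, rt
Reagents that add atoms: none
Why: Acid-catalysed 1,4-elimination of water: the tertiary, benzylic and allylic C8 hydroxyl ionizes and the cation loses the C5 proton, the gain of aromaticity making this far faster than protonation of the isolated 1,1-disubstituted alkene under weak acid.

Step 14
Reactants: 23 3-isopropyl-1,2,4-trimethoxy-7-methyl-8-(4-methylpent-4-en-1-yl)naphthalene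
Product: 24 3-isopropyl-2-methoxy-7-methyl-8-(4-methylpent-4-en-1-yl)naphthalene-1,4-dione
Conditions: (NH4)2Ce(NO3)6, MeCN/H2O, 0 °C
Reagents that add atoms: water, O
Why: Oxidative demethylation: two one-electron oxidations of the electron-rich ring with water attack at C1 and C4 release two molecules of methanol and give the para-quinone with the C2 methoxy retained; any ortho-quinone isomer would converge in step 15.

Step 15
Reactants: 24 3-isopropyl-2-methoxy-7-methyl-8-(4-methylpent-4-en-1-yl)naphthalene-1,4-dione
Product: 25 2-hydroxy-3-isopropyl-7-methyl-8-(4-methylpent-4-en-1-yl)naphthalene-1,4-dione (salvipisone)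
Conditions: NaOH, THF/H2O, rt; then 1 M HCl
Reagents that add atoms: sodium hydroxide, [Na+].[OH-]
Why: Addition–elimination of hydroxide at C2 of the vinylogous ester (saponification of a 2-methoxy-1,4-naphthoquinone) gives the stabilized hydroxyquinone anion, protonated on acidification; the remote alkene is inert to base.

Step 16
Reactants: 25 2-hydroxy-3-isopropyl-7-methyl-8-(4-methylpent-4-en-1-yl)naphthalene-1,4-dione (salvipisone)
Product: 26 3-isopropyl-7-methyl-8-(4-methylpent-4-en-1-yl)-1,4-dioxo-1,4-dihydronaphthalen-2-yl acetate (acetylsalvipisone)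
Conditions: Ac2O, pyridine, DMAP (cat.), CH2Cl2, 0 °C to rt
Reagents that add atoms: acetic anhydride, CC(=O)OC(C)=O
Why: O-acylation of the acidic enolic hydroxyl with acetic anhydride under nucleophilic catalysis by DMAP.

Compound list

1 | 1,2,4-trimethoxybenzene | COc1ccc(OC)c(OC)c1 | starting material
2 | acetone | CC(C)=O | starting material
3 | (2,3,6-trimethoxyphenyl)lithium | [Li]c1c(OC)ccc(OC)c1OC | intermediate
4 | 2-(2,3,6-trimethoxyphenyl)propan-2-ol | CC(C)(O)c1c(OC)ccc(OC)c1OC | intermediate
5 | 2-isopropyl-1,3,4-trimethoxybenzene | CC(C)c1c(OC)ccc(OC)c1OC | intermediate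
6 | 1-[chloro(methoxy)methyl]-3-isopropyl-2,4,5-trimethoxybenzene | COC(Cl)c1cc(OC)c(OC)c(C(C)C)c1OC | intermediate
7 | 3-isopropyl-2,4,5-trimethoxybenzaldehyde | COc1cc(C=O)c(OC)c(C(C)C)c1OC | intermediate
8 | 2-bromo-5-isopropyl-3,4,6-trimethoxybenzaldehyde | COc1c(Br)c(C=O)c(OC)c(C(C)C)c1OC | intermediate
9 | (2-bromo-5-isopropyl-3,4,6-trimethoxyphenyl)methanol | COc1c(Br)c(CO)c(OC)c(C(C)C)c1OC | intermediate
10 | 1-bromo-2-(bromomethyl)-4-isopropyl-3,5,6-trimethoxybenzene | COc1c(Br)c(CBr)c(OC)c(C(C)C)c1OC | intermediate
11 | vinylmagnesium bromide | C=C[Mg]Br | starting material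
12 | 1-allyl-2-bromo-5-isopropyl-3,4,6-trimethoxybenzene | C=CCc1c(Br)c(OC)c(OC)c(C(C)C)c1OC | intermediate
13 | 5-oxohexanoic acid | CC(=O)CCCC(=O)O | starting material
14 | 5-methylhex-5-enoic acid | C=C(C)CCCC(=O)O | intermediate
15 | 1-(1H-imidazol-1-yl)-5-methylhex-5-en-1-one | C=C(C)CCCC(=O)n1ccnc1 | intermediate
16 | N-methoxy-N,5-dimethylhex-5-enamide | C=C(C)CCCC(=O)N(C)OC | intermediate
17 | (2-allyl-4-isopropyl-3,5,6-trimethoxyphenyl)lithium | C=CCc1c([Li])c(OC)c(OC)c(C(C)C)c1OC | intermediate
18 | lithium 1-(2-allyl-4-isopropyl-3,5,6-trimethoxyphenyl)-1-[methoxy(methyl)amino]-5-methylhex-5-en-1-olate | C=CCc1c(C(O[Li])(CCCC(C)=C)N(C)OC)c(OC)c(OC)c(C(C)C)c1OC | intermediate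
19 | 1-(2-allyl-4-isopropyl-3,5,6-trimethoxyphenyl)-5-methylhex-5-en-1-one | C=CCc1c(C(=O)CCCC(C)=C)c(OC)c(OC)c(C(C)C)c1OC | intermediate
20 | isopropenylmagnesium bromide | C=C(C)[Mg]Br | starting material
21 | 3-(2-allyl-4-isopropyl-3,5,6-trimethoxyphenyl)-2,7-dimethylocta-1,7-dien-3-ol (racemic) | C=CCc1c(C(O)(CCCC(C)=C)C(C)=C)c(OC)c(OC)c(C(C)C)c1OC | intermediate
22 | 6-isopropyl-5,7,8-trimethoxy-2-methyl-1-(4-methylpent-4-en-1-yl)-1,4-dihydronaphthalen-1-ol (racemic; the 5,8-dihydronaphthalen-8-ol in quinone numbering) | C=C(C)CCCC1(O)C(C)=CCc2c(OC)c(C(C)C)c(OC)c(OC)c21 | intermediate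
23 | 3-isopropyl-1,2,4-trimethoxy-7-methyl-8-(4-methylpent-4-en-1-yl)naphthalene | C=C(C)CCCc1c(C)ccc2c(OC)c(C(C)C)c(OC)c(OC)c12 | intermediate
24 | 3-isopropyl-2-methoxy-7-methyl-8-(4-methylpent-4-en-1-yl)naphthalene-1,4-dione | C=C(C)CCCc1c(C)ccc2c1C(=O)C(OC)=C(C(C)C)C2=O | intermediate
25 | 2-hydroxy-3-isopropyl-7-methyl-8-(4-methylpent-4-en-1-yl)naphthalene-1,4-dione (salvipisone) | C=C(C)CCCc1c(C)ccc2c1C(=O)C(O)=C(C(C)C)C2=O | intermediate
26 | 3-isopropyl-7-methyl-8-(4-methylpent-4-en-1-yl)-1,4-dioxo-1,4-dihydronaphthalen-2-yl acetate (acetylsalvipisone) | C=C(C)CCCc1c(C)ccc2c1C(=O)C(OC(C)=O)=C(C(C)C)C2=O | target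

Total step count: 16 (steps 1–7 and 10–16 on the main line, steps 8–9 for the amide fragment).
Longest linear sequence: 14 steps, from 1 to 26.

Steps most likely to fail

Step 12 (key step). The allyl double bond may migrate into conjugation with the arene before closure, which would lead to five-membered closure. Alternatively, the alkylidene loaded on the allyl arm may fail to engage the gem-disubstituted alkene beside the fully substituted carbinol carbon, so that intermolecular metathesis through the remote alkene takes over. The fallback closes the benzo ring on a less hindered diene that lacks the third alkene and attaches the side chain afterwards by cross-coupling. It sets out from bromide 12: aryllithium 17 (n-BuLi, THF, −78 °C) would be added to methacrolein to give 1-(2-allyl-4-isopropyl-3,5,6-trimethoxyphenyl)-2-methylprop-2-en-1-ol F1. Metathesis with the same ruthenium catalyst should close it to 6-isopropyl-5,7,8-trimethoxy-2-methyl-1,4-dihydronaphthalen-1-ol F2. Swern oxidation would give the ring ketone, which tautomerizes at once to 6-isopropyl-5,7,8-trimethoxy-2-methylnaphthalen-1-ol F3. Tf2O and pyridine would convert this into 6-isopropyl-5,7,8-trimethoxy-2-methylnaphthalen-1-yl trifluoromethanesulfonate F4. Negishi coupling (Pd(OAc)2, SPhos, THF, 60 °C) with (4-methylpent-4-en-1-yl)zinc bromide F5, made from 5-bromo-2-methylpent-1-ene (assumed purchasable) and zinc dust with LiCl, should deliver naphthalene 23, where the route is rejoined before step 14.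

Step 11. The Grignard reagent may enolize the ketone instead of adding, or be kept from the carbonyl group, which is twisted between two ortho substituents, so that 19 is returned. The fallback exchanges the roles of nucleophile and carbonyl partner and sets out from 12 and 16. Amide 16 and isopropenylmagnesium bromide 20 (THF, 0 °C) would give 2,7-dimethylocta-1,7-dien-3-one F6. Aryllithium 17, generated from bromide 12 as in step 10, would then add to the carbonyl group of F6 (THF, −78 °C, with LaCl3·2LiCl if conjugate addition intrudes) to give carbinol 21 directly, where the route is rejoined before step 12.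

Step 4. Bromine may attack ipso at the formyl-bearing carbon, the most electron-rich position, with loss of the formyl group, or substitution at the only weakly activated ring position may be too slow. The fallback replaces electrophilic substitution by directed metalation and sets out from aldehyde 7. Reduction with NaBH4 (MeOH, 0 °C) would give (3-isopropyl-2,4,5-trimethoxyphenyl)methanol F7. n-BuLi (2.2 equiv) with TMEDA should remove the only ring hydrogen, which is flanked by the lithium alkoxide arm and a methoxy group, to give the dilithio species lithium (2-lithio-5-isopropyl-3,4,6-trimethoxyphenyl)methanolate F8. Quenching with 1,2-dibromotetrachloroethane would give bromo alcohol 9, where the route is rejoined before step 6.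

Further compounds

F1 | step 12 | 1-(2-allyl-4-isopropyl-3,5,6-trimethoxyphenyl)-2-methylprop-2-en-1-ol (racemic) | C=CCc1c(C(O)C(C)=C)c(OC)c(OC)c(C(C)C)c1OC
F2 | step 12 | 6-isopropyl-5,7,8-trimethoxy-2-methyl-1,4-dihydronaphthalen-1-ol (racemic) | CC1=CCc2c(OC)c(C(C)C)c(OC)c(OC)c2C1O
F3 | step 12 | 6-isopropyl-5,7,8-trimethoxy-2-methylnaphthalen-1-ol | Cc1ccc2c(OC)c(C(C)C)c(OC)c(OC)c2c1O
F4 | step 12 | 6-isopropyl-5,7,8-trimethoxy-2-methylnaphthalen-1-yl trifluoromethanesulfonate | Cc1ccc2c(OC)c(C(C)C)c(OC)c(OC)c2c1OS(=O)(=O)C(F)(F)F
F5 | step 12 | (4-methylpent-4-en-1-yl)zinc bromide | C=C(C)CCC[Zn]Br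
F6 | step 11 | 2,7-dimethylocta-1,7-dien-3-one | C=C(C)CCCC(=O)C(C)=C
F7 | step 4 | (3-isopropyl-2,4,5-trimethoxyphenyl)methanol | COc1cc(CO)c(OC)c(C(C)C)c1OC
F8 | step 4 | lithium (2-lithio-5-isopropyl-3,4,6-trimethoxyphenyl)methanolate | COc1c([Li])c(CO[Li])c(OC)c(C(C)C)c1OC
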